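**Retrosynthetic overview**
1. Feature: in the target γ-lactone (O1, C2=O, C3, C4, C5), C4 carries two oxygenated carbons, the ring carbon C5 (bonded to O1 and ring B) and the exocyclic CH2OH carbon. If the C2 acyl group sits on the CH2OH oxygen instead of O1, these two carbons trade ring and side-chain roles. The crowded cis pair C3-benzyl/C4-CH2OH then becomes an easy trans pair C3-benzyl/C4-(C5 arm).
2. Disconnection of C2–O1: the target lactone goes back to that isomeric lactone, with the future CH2OH carbon held at the aldehyde level as a (+)-menthyl acetal so that the forward acyl shift cannot reverse. The C5 carbinol comes from an aryl ketone, and the ketone from a dithiane.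
3. Disconnection of C4–C5 and C3–CH2(ring A) in one operation: ring B dithiane anion, (5S)-menthyloxyfuranone and ring A benzyl bromide.
4. Ring order: rings A and B arrive with vanillin. The auxiliary lactone ring is made first, from the furan ring of furfural. The target lactone ring closes in step 10 while the auxiliary ring opens.

Key step: step 7

Remark: the labels C2–C5 of the target lactone are kept for the same atoms in all intermediates, while locants in the systematic names of 13–16 follow the auxiliary ring, whose C5 is the acetal carbon. Ring A is the arene of the benzyl group, ring B the arene on C5, TIPS is triisopropylsilyl, and menthyl is (1S,2R,5S)-2-isopropyl-5-methylcyclohexyl.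

Step 1
Reactants: 1 furfural
Product: 2 5-hydroxyfuran-2(5H)-one (racemic lactol)
Conditions: O2, visible light, rose bengal disodium salt (C20H2Cl4I4Na2O5, cat.), MeOH, 0–20 °C
Reagents that add atoms: dioxygen, O=O
Why: Dye-sensitised singlet-oxygen [4+2] cycloaddition to the furan gives an endoperoxide whose methanolysis expels the formyl carbon as methyl formate, which is the standard photo-oxygenation of furfural; the lactol carbon is left racemic on purpose.

Step 2
Reactants: 2 5-hydroxyfuran-2(5H)-one; 3 (+)-menthol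
Product: 5 (5S)-5-[(1S,2R,5S)-menthyloxy]furan-2(5H)-one, via C5-epimeric acetal mixture 4 (not isolated)
Conditions: p-toluenesulfonic acid monohydrate (cat.), toluene, Dean–Stark reflux; crystallisation from hexane, −20 °C; mother liquor re-equilibrated with the same acid and crystallised again
Reagents that add atoms: none
Why: Acid-catalysed acetalisation of the lactol gives both acetal epimers, and the (5S) epimer (mirror image of the crystalline epimer of the (−)-menthol series) should crystallise while the acetal carbon epimerises under the acid, so the stereocentre is fixed by crystallisation-driven selection relayed from (+)-menthol.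

Step 3
Reactants: 6 vanillin
Product: 7 3-methoxy-4-(triisopropylsilyloxy)benzaldehyde
Conditions: TIPSCl, imidazole, DMF, rt
Reagents that add atoms: triisopropylsilyl chloride, CC(C)[Si](Cl)(C(C)C)C(C)C
Why: Imidazole-promoted silylation of a phenol; TIPS tolerates n-BuLi and mild base and leaves with fluoride, whereas a benzyl ether could not be hydrogenolysed later without cutting the benzylic C5–O1 bond.

Step 4
Reactants: 7 3-methoxy-4-(triisopropylsilyloxy)benzaldehyde; 8 propane-1,3-dithiol
Product: 9 2-[3-methoxy-4-(triisopropylsilyloxy)phenyl]-1,3-dithiane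
Conditions: BF3·OEt2 (10 mol%), CH2Cl2, 0 °C to rt
Reagents that add atoms: none
Why: Lewis-acid-catalysed dithioacetalisation of an aromatic aldehyde installs the umpolung handle that turns the future C5 into a nucleophile.

Step 5
Reactants: 7 3-methoxy-4-(triisopropylsilyloxy)benzaldehyde
Product: 10 [3-methoxy-4-(triisopropylsilyloxy)phenyl]methanol
Conditions: NaBH4, MeOH/THF, 0 °C
Reagents that add atoms: none
Why: Borohydride reduction of an aldehyde, which leaves the aryl silyl ether untouched at this temperature.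

Step 6
Reactants: 10 [3-methoxy-4-(triisopropylsilyloxy)phenyl]methanol
Product: 11 3-methoxy-4-(triisopropylsilyloxy)benzyl bromide
Conditions: PBr3 (0.4 equiv), Et2O, 0 °C; short silica plug, used at once
Reagents that add atoms: phosphorus tribromide, BrP(Br)Br
Why: Bromide displaces the phosphite ester of a benzylic alcohol; the electron-rich bromide is labile and is therefore not stored.

Step 7
Reactants: 9 2-[3-methoxy-4-(triisopropylsilyloxy)phenyl]-1,3-dithiane; 5 (5S)-5-[(1S,2R,5S)-menthyloxy]furan-2(5H)-one; 11 3-methoxy-4-(triisopropylsilyloxy)benzyl bromide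
Product: 14 (3S,4S,5S)-3-[3-methoxy-4-(triisopropylsilyloxy)benzyl]-4-{2-[3-methoxy-4-(triisopropylsilyloxy)phenyl]-1,3-dithian-2-yl}-5-[(1S,2R,5S)-menthyloxy]oxolan-2-one (trans,trans), via 2-lithiodithiane 12 (not isolated), via lithium lactone enolate 13 (not isolated)
Conditions: 9, n-BuLi (1.05 equiv), THF, −78 to −20 °C; −78 °C, 5 in THF; DMPU (4 equiv), then 11, −78 to −20 °C; sat. aq. NH4Cl
Reagents that add atoms: none
Why: n-BuLi removes the C2–H of dithiane 9 to give the sulfur- and aryl-stabilised carbanion 12, which adds to the β-carbon of butenolide 5 (C4–C5 bond) to give lithium enolate 13, and 13 is C-benzylated by bromide 11 in an SN2 step (C3–CH2 bond). The closest known reaction type is the tandem Michael addition–enolate alkylation of 2-aryl-1,3-dithiane anions on butenolides and 5-alkoxyfuran-2(5H)-ones. No ring is closed, and the five-membered auxiliary lactone is carried through intact. C4 is set by the acetal carbon, whose bulky menthyloxy group blocks one face of the flat butenolide so that 12 enters anti to it, and C3 is set by the new quaternary dithianyl group, which shields its own face of the enolate so that 11 enters anti, giving the trans,trans lactone. The step needs 1,4- over 1,2-addition, secured by the soft delocalised carbanion and the reversibility of carbonyl addition at −78 °C, and C-monoalkylation, secured by DMPU activation of the enolate, the high SN2 reactivity of the benzylic bromide and the shielding of the remaining C3–H in the product.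

Step 8
Reactants: 14 trans,trans dithianyl lactone
Product: 15 (3S,4S,5S)-3-[3-methoxy-4-(triisopropylsilyloxy)benzyl]-4-[3-methoxy-4-(triisopropylsilyloxy)benzoyl]-5-[(1S,2R,5S)-menthyloxy]oxolan-2-one
Conditions: MeI (excess), CaCO3, MeCN/H2O 9:1, 45 °C
Reagents that add atoms: water, O
Why: Alkylative dithiane hydrolysis, in which S-methylation makes a sulfonium leaving group and water captures the ring B-stabilised thionium ion; the CaCO3 buffer keeps the medium neutral, so the acetal, the TIPS ethers and C4 (already in its favoured trans,trans arrangement) should stay untouched and β-elimination at the acetal carbon should be avoided.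

Step 9
Reactants: 15 aryl ketone
Product: 16 (3S,4R,5S)-4-{(R)-hydroxy[3-methoxy-4-(triisopropylsilyloxy)phenyl]methyl}-3-[3-methoxy-4-(triisopropylsilyloxy)benzyl]-5-[(1S,2R,5S)-menthyloxy]oxolan-2-one
Conditions: Me-CBS [1-methyl-3,3-diphenyltetrahydro-1H,3H-pyrrolo[1,2-c][1,3,2]oxazaborole, 0.3 equiv; enantiomer chosen for the carbinol configuration of 16], BH3·SMe2 (1.2 equiv), THF, −30 °C; MeOH quench at −30 °C, pH 7 buffer
Reagents that add atoms: none
Why: Corey–Bakshi–Shibata reduction with ring B as the large group should deliver hydride in the sense dictated by the chosen oxazaborolidine enantiomer and so set C5 as R under catalyst control; the substrate's own bias should be small because both ring neighbours of C4 turn only hydrogens to the face that carries the aroyl group.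

Step 10
Reactants: 16 (R)-carbinol
Product: 19 (3S,4S,5R)-4-(hydroxymethyl)-3-[3-methoxy-4-(triisopropylsilyloxy)benzyl]-5-[3-methoxy-4-(triisopropylsilyloxy)phenyl]oxolan-2-one, via menthyl hemiacetal 17 (not isolated), via C4 carbaldehyde 18 (not isolated)
Conditions: NaBH4 (2 equiv), 1,8-diazabicyclo[5.4.0]undec-7-ene (DBU, 0.2 equiv), THF/i-PrOH 4:1, −20 to 0 °C; AcOH quench to pH 6 as soon as 16 is consumed
Reagents that add atoms: none
Why: Proposed new method: base-assisted addition of the C5 oxygen to C2 (5-exo-trig, through a 2,6-dioxabicyclo[2.2.1]heptan-1-olate in which ring B sits exo) is followed by cleavage of the bond from C2 to the acetal oxygen, because a hemiacetal oxide is a better leaving group than an alkoxide; hemiacetal 17 then loses (+)-menthol to give aldehyde 18, and NaBH4 should reduce 18 faster than C4 can enolise, so C3, C4 and C5 are carried over unchanged and appear as the 3,4-cis-4,5-trans lactone; the closest known reaction types are the base-mediated translactonisation of 4-(α-hydroxybenzyl)butyrolactones and the hydroxide opening of 5-menthyloxybutyrolactones with NaBH4 capture of the released aldehyde, and the new element is an internal alkoxide as acyl acceptor on such a pseudo-ester.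

Step 11
Reactants: 19 bis-TIPS lactone
Product: 20 (3S,4S,5R)-3-(4-hydroxy-3-methoxybenzyl)-5-(4-hydroxy-3-methoxyphenyl)-4-(hydroxymethyl)oxolan-2-one (target)
Conditions: Bu4NF (2.2 equiv) premixed with AcOH (2.4 equiv), THF, 0 °C
Reagents that add atoms: none
Why: Fluoride cleavage of aryl silyl ethers; the acetic acid keeps the liberated phenols protonated, which should prevent para-quinone-methide expulsion of the carboxylate at C5, epimerisation at C3 and migration of the acyl group to the CH2OH oxygen.

**Compound list**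
1 | furfural | O=Cc1ccco1 | starting material
2 | 5-hydroxyfuran-2(5H)-one (racemic) | O=C1C=CC(O)O1 | intermediate
3 | (+)-menthol, (1S,2R,5S) | CC(C)[C@H]1CC[C@H](C)C[C@@H]1O | starting material
4 | 5-[(1S,2R,5S)-menthyloxy]furan-2(5H)-one, mixture of C5 epimers | O=C1C=CC(O[C@H]2C[C@@H](C)CC[C@@H]2C(C)C)O1 | intermediate
5 | (5S)-5-[(1S,2R,5S)-menthyloxy]furan-2(5H)-one | O=C1C=C[C@@H](O[C@H]2C[C@@H](C)CC[C@@H]2C(C)C)O1 | intermediate
6 | vanillin | O=Cc1ccc(O)c(OC)c1 | starting material
7 | 3-methoxy-4-(triisopropylsilyloxy)benzaldehyde | O=Cc1ccc(O[Si](C(C)C)(C(C)C)C(C)C)c(OC)c1 | intermediate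
8 | propane-1,3-dithiol | SCCCS | starting material
9 | 2-[3-methoxy-4-(triisopropylsilyloxy)phenyl]-1,3-dithiane | CC(C)[Si](C(C)C)(C(C)C)Oc1ccc(C2SCCCS2)cc1OC | intermediate
10 | [3-methoxy-4-(triisopropylsilyloxy)phenyl]methanol | OCc1ccc(O[Si](C(C)C)(C(C)C)C(C)C)c(OC)c1 | intermediate
11 | 3-methoxy-4-(triisopropylsilyloxy)benzyl bromide | COc1cc(CBr)ccc1O[Si](C(C)C)(C(C)C)C(C)C | intermediate
12 | 2-lithio derivative of 9 | [Li]C1(c2ccc(O[Si](C(C)C)(C(C)C)C(C)C)c(OC)c2)SCCCS1 | intermediate
13 | lithium enolate of the trans 4-dithianyl-5-menthyloxy lactone | [Li]OC1=C[C@H](C2(c3ccc(O[Si](C(C)C)(C(C)C)C(C)C)c(OC)c3)SCCCS2)[C@@H](O[C@H]2C[C@@H](C)CC[C@@H]2C(C)C)O1 | intermediate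
14 | (3S,4S,5S) trans,trans 3-benzyl-4-(2-aryl-1,3-dithian-2-yl)-5-menthyloxyoxolan-2-one | O=C1O[C@H](O[C@H]2C[C@@H](C)CC[C@@H]2C(C)C)[C@@H](C2(c3ccc(O[Si](C(C)C)(C(C)C)C(C)C)c(OC)c3)SCCCS2)[C@@H]1Cc1ccc(O[Si](C(C)C)(C(C)C)C(C)C)c(OC)c1 | intermediate
15 | (3S,4S,5S) 4-aroyl-3-benzyl-5-menthyloxyoxolan-2-one | O=C1O[C@H](O[C@H]2C[C@@H](C)CC[C@@H]2C(C)C)[C@@H](C(=O)c2ccc(O[Si](C(C)C)(C(C)C)C(C)C)c(OC)c2)[C@@H]1Cc1ccc(O[Si](C(C)C)(C(C)C)C(C)C)c(OC)c1 | intermediate
16 | (3S,4R,5S) 4-[(R)-aryl(hydroxy)methyl]-3-benzyl-5-menthyloxyoxolan-2-one | O=C1O[C@H](O[C@H]2C[C@@H](C)CC[C@@H]2C(C)C)[C@@H]([C@@H](O)c2ccc(O[Si](C(C)C)(C(C)C)C(C)C)c(OC)c2)[C@@H]1Cc1ccc(O[Si](C(C)C)(C(C)C)C(C)C)c(OC)c1 | intermediate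
17 | transposed lactone carrying CH(OH)(O-menthyl) on C4 | COc1cc(C[C@@H]2C(=O)O[C@@H](c3ccc(O[Si](C(C)C)(C(C)C)C(C)C)c(OC)c3)[C@@H]2[C@H](O)O[C@H]4C[C@@H](C)CC[C@@H]4C(C)C)ccc1O[Si](C(C)C)(C(C)C)C(C)C | intermediate
18 | transposed lactone carrying CHO on C4 (3,4-cis, 4,5-trans) | COc1cc(C[C@@H]2C(=O)O[C@@H](c3ccc(O[Si](C(C)C)(C(C)C)C(C)C)c(OC)c3)[C@@H]2C=O)ccc1O[Si](C(C)C)(C(C)C)C(C)C | intermediate
19 | (3S,4S,5R) bis-TIPS ether of the target | COc1cc(C[C@@H]2C(=O)O[C@@H](c3ccc(O[Si](C(C)C)(C(C)C)C(C)C)c(OC)c3)[C@@H]2CO)ccc1O[Si](C(C)C)(C(C)C)C(C)C | intermediate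
20 | (3S,4S,5R)-3-(4-hydroxy-3-methoxybenzyl)-5-(4-hydroxy-3-methoxyphenyl)-4-(hydroxymethyl)oxolan-2-one | COc1cc(C[C@@H]2C(=O)O[C@@H](c3ccc(O)c(OC)c3)[C@@H]2CO)ccc1O | target

**Step count**
Total: 11 steps.
Longest linear sequence: 8 steps (6 → 7 → 10 → 11 → 14 → 15 → 16 → 19 → 20).

**Steps most likely to fail**

1. Step 10.
   - Risk: the acyl shift may be slow through the strained bicyclic intermediate. The transient aldehyde may enolise before hydride arrives, which would epimerise C4 or cause β-elimination of the C5 carboxylate. After reduction, the new primary alkoxide may pull the acyl group back onto the CH2O oxygen.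
   - Fallback (known chemistry only): it sets out from 14 and comes back at 20. LiOH (THF/H2O, 0 °C) opens the pseudo-ester of 14 while NaBH4 in the same flask reduces the released formyl group. Acidification with citric acid gives the hydroxy acid F1, which closes with catalytic pyridinium p-toluenesulfonate to the trans dithianyl butyrolactone F2. Me(MeO)NH·HCl/AlMe3 (CH2Cl2, 0 °C) opens F2 to the hydroxy Weinreb amide F3. Its primary alcohol is capped at once (TBSCl, imidazole, DMF) as the TBS ether F4, so the CH2O oxygen can no longer compete for the acyl group. MeI/CaCO3 as in step 8 gives the keto amide F5, and Me-CBS/BH3·SMe2 as in step 9, with the catalyst enantiomer that leads to the drawn configuration, gives the (R)-carbinol amide F6. Catalytic pyridinium p-toluenesulfonate in toluene then closes F6 on its only free hydroxyl, with loss of N,O-dimethylhydroxylamine, to the tris-silylated lactone F7. Buffered fluoride as in step 11 (3.5 equiv) removes all three silyl groups and gives 20.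

2. Step 9.
   - Risk: poor facial selectivity, because the branched C4 substituent competes in effective size with ring B. This would erode catalyst control at C5.
   - Fallback: it sets out from 15 and comes back at 16. A Luche reduction without any chiral reagent (NaBH4, CeCl3·7H2O, MeOH/THF, −78 °C) gives 16 together with the C5-epimeric (S)-carbinol F8. The two diastereomers are separated by chromatography. F8 is oxidised back to 15 with MnO2 (CH2Cl2, rt) and recycled, so C5 is secured by separation and recycling instead of asymmetric induction.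

3. Step 7.
   - Risk: proton transfer between enolate, product and unreacted dithiane, retro-Michael loss of the dithiane anion on warming, or decay of the labile bromide before alkylation. Any of these would give incomplete or double benzylation.
   - Fallback: it sets out from 9 and 5 and comes back at 14. The two bond formations are decoupled. After the conjugate addition of 12 to 5, the enolate is protonated at −78 °C (NH4Cl) and the trans Michael adduct F9 is isolated and purified. F9 is then deprotonated with LDA (THF/DMPU, −78 °C), which regenerates 13 free of excess carbanion. Alkylation with fresh 11 occurs anti to the dithianyl group and gives 14.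

**Further compounds**
F1 | step 10 | (2S,3S)-4-hydroxy-2-(ring A benzyl)-3-[2-(ring B aryl)-1,3-dithian-2-yl]butanoic acid | OC(=O)[C@@H](Cc1ccc(O[Si](C(C)C)(C(C)C)C(C)C)c(OC)c1)[C@@H](CO)C1(c2ccc(O[Si](C(C)C)(C(C)C)C(C)C)c(OC)c2)SCCCS1
F2 | step 10 | (3S,4S)-3-(ring A benzyl)-4-[2-(ring B aryl)-1,3-dithian-2-yl]oxolan-2-one | O=C1OC[C@@H](C2(c3ccc(O[Si](C(C)C)(C(C)C)C(C)C)c(OC)c3)SCCCS2)[C@@H]1Cc1ccc(O[Si](C(C)C)(C(C)C)C(C)C)c(OC)c1
F3 | step 10 | (2S,3S)-4-hydroxy-N-methoxy-N-methyl-2-(ring A benzyl)-3-[2-(ring B aryl)-1,3-dithian-2-yl]butanamide | CON(C)C(=O)[C@@H](Cc1ccc(O[Si](C(C)C)(C(C)C)C(C)C)c(OC)c1)[C@@H](CO)C1(c2ccc(O[Si](C(C)C)(C(C)C)C(C)C)c(OC)c2)SCCCS1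
F4 | step 10 | O-TBS ether of F3 | CON(C)C(=O)[C@@H](Cc1ccc(O[Si](C(C)C)(C(C)C)C(C)C)c(OC)c1)[C@@H](CO[Si](C)(C)C(C)(C)C)C1(c2ccc(O[Si](C(C)C)(C(C)C)C(C)C)c(OC)c2)SCCCS1
F5 | step 10 | (2S,3S)-3-(TBSO-methyl)-N-methoxy-N-methyl-2-(ring A benzyl)-4-oxo-4-(ring B aryl)butanamide | CON(C)C(=O)[C@@H](Cc1ccc(O[Si](C(C)C)(C(C)C)C(C)C)c(OC)c1)[C@@H](CO[Si](C)(C)C(C)(C)C)C(=O)c1ccc(O[Si](C(C)C)(C(C)C)C(C)C)c(OC)c1
F6 | step 10 | (2S,3S,4R)-4-hydroxy analogue of F5 | CON(C)C(=O)[C@@H](Cc1ccc(O[Si](C(C)C)(C(C)C)C(C)C)c(OC)c1)[C@@H](CO[Si](C)(C)C(C)(C)C)[C@@H](O)c1ccc(O[Si](C(C)C)(C(C)C)C(C)C)c(OC)c1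
F7 | step 10 | (3S,4S,5R) target lactone with CH2OTBS and two aryl OTIPS groups | COc1cc(C[C@@H]2C(=O)O[C@@H](c3ccc(O[Si](C(C)C)(C(C)C)C(C)C)c(OC)c3)[C@@H]2CO[Si](C)(C)C(C)(C)C)ccc1O[Si](C(C)C)(C(C)C)C(C)C
F8 | step 9 | C5 epimer of 16, (S)-carbinol | O=C1O[C@H](O[C@H]2C[C@@H](C)CC[C@@H]2C(C)C)[C@@H]([C@H](O)c2ccc(O[Si](C(C)C)(C(C)C)C(C)C)c(OC)c2)[C@@H]1Cc1ccc(O[Si](C(C)C)(C(C)C)C(C)C)c(OC)c1
F9 | step 7 | (4S,5S)-4-[2-(ring B aryl)-1,3-dithian-2-yl]-5-[(1S,2R,5S)-menthyloxy]oxolan-2-one | O=C1O[C@H](O[C@H]2C[C@@H](C)CC[C@@H]2C(C)C)[C@@H](C2(c3ccc(O[Si](C(C)C)(C(C)C)C(C)C)c(OC)c3)SCCCS2)C1
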